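## Structural features

The target is an icetexane, a 9(10→20)-abeo-abietane. Ring A is a cyclohexane (C1–C5, C10), ring B a seven-membered carbocycle (C5, C6, C7, C8, C9, C20, C10), and ring C a fully substituted 12-hydroxy-13-isopropyl-11,14-benzoquinone fused to ring B at C8–C9. A γ-enol lactone (C19–O–C6=C7) bridges C4 and C5. Ring B is a cross-conjugated cycloheptatriene: C6=C7 and C10=C20 flank the quinone bond C8=C9, and C5 is its only sp3 atom. There are three stereocentres: the quaternary C4 (S; α-methyl, β-carboxyl carbon C19) lies next to C5 (R; α-H), and C1 (R; β-OH) is 1,4-cis to C19. The lactone demands that C19 and C6 be cis on ring A. Fragile elements are the enol lactone (an acyl donor), the acidic hydroxyquinone, the doubly allylic C5–H, and the allylic C1 alcohol, which could also lactonise onto C19 if freed too early. The real difficulty is a hexasubstituted ring C with the correct O/O/isopropyl/O sequence on a seven-membered ring, a quaternary C4 next to C5, and the late introduction of two quinone-conjugated alkenes without moving the C5 hydrogen. The key step exploits the four contiguous ring-C carbons C11(O)–C12(O)–C13(iPr)–C14(O) together with the fusion bond C8–C9: the four carbons map onto a squaric ester and C8=C9 onto an alkene of ring B.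

## Logic of the disconnections

37 ⇒ 36. The C1 O–Si bond is cut last. The C1 hydroxyl is 1,4-cis to C19 and could form a bridged lactone while the acid is free, so it stays masked until the enol lactone exists. The forward step needs a fluoride source that is neither basic nor nucleophilic toward the enol lactone.

36 ⇒ 34 (through 35). The acyl–oxygen bond C19–O–C6 and the enol double bond C6=C7 are traced back to a C6 ketone and a C19 acid, re-masked as dioxolane and tert-butyl ester, with C12–OH as its isopropyl ether. This replaces the most electrophilic group by three robust ones. The demand is that one acidic operation unmasks all three and dehydrates toward C7 and not toward C5.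

34 ⇒ 32 ⇒ 31. The C10=C20 bond is removed by trading it for the quinone oxidation level (quinone with C20H2–C10H ⇄ hydroquinone with C10=C20). The gain is a saturated C10–C20 unit that tolerates organolithium chemistry and heat. The forward step must enolise through C20; the competing site C7 has no onward path because C6 carries no hydrogen. Reoxidation must be done without base.

31 ⇒ 29 (key). The C8–C14 bond is cut and C11–C14 re-formed, which collapses ring C to a four-membered ring. All four substituted carbons C11–C14 then come from one small building block, and no hexasubstituted arene has to be made. The demand is an alkenyl group at C11 with the double bond at C8=C9, a hydrogen on C8, and thermal stability of ketal, ester and silyl ether.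

29 ⇒ 27 + 4. The C9–C11 bond is cut as a polar addition of a C9 nucleophile to the more electrophilic carbonyl of 4. This makes the route convergent. The C9 metal must be generated without touching the tert-butyl ester and with the double bond fixed at C8=C9 and not at C9=C20.

4 ⇒ 1 + 2. The C13–isopropyl bond is cut, an addition–transposition on a symmetrical squarate. The forward step must stop at mono-addition.

27 ⇒ 26 ⇒ 25. C9–Sn and C9–O(triflyl) are interconverted back to a ring-B enol silane. A cyclic C9 ketone has two similar α-methylenes (C8 and C20), so enolising it would be regiochemically ambiguous; the enol silane carries the C8=C9 position by construction. The triflation must not let the enolate equilibrate.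

25 ⇒ 24 ⇒ 23 ⇒ 22. The C8=C9 bond is cut by ring-closing metathesis, which opens ring B to two arms on ring A. The enol silane arm goes back to a methyl ketone, and that to a terminal alkyne, an inert placeholder through Grignard, oxidation and Lewis-acid steps. The demands are metathesis onto a 1,1-disubstituted enol silane and kinetic enolisation at the methyl group.

22 ⇒ 21 ⇒ 20 ⇒ 17. The C6 ketal is opened to the ketone, C6–C7 is cut as an allyl addition to a C6 aldehyde, and the aldehyde is taken back to a primary alcohol. The gain is a one-carbon side chain on C5. The β,γ-unsaturated ketone must not conjugate, and the hindered ketone must ketalise.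

17 ⇒ 16 ⇒ 15 ⇒ 14. Protecting-group changes and the C1 C–H bond are removed, back to a C1 ketone. The ketone is what makes C10 nucleophilic in the preceding step. The reduction must deliver the equatorial 1β-alcohol.

14 ⇒ 12 + 13. The C10–C20 bond is cut as an enolate alkylation. The enol silane left by the cycloaddition defines the enolate position (C1=C10), so no regiochemical choice between C2 and C10 arises. The alkylation must occur anti to the C5 side chain.

12 ⇒ 11 ⇒ 10. The C19 ester is taken back through the acid to an aldehyde, because the aldehyde is the dienophile activating group that allows asymmetric catalysis. The forward steps must spare the enol silane.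

10 ⇒ 8 + 9. The C4–C5 and C2–C3 bonds are cut (Diels–Alder). One step then builds ring A with the quaternary C4 and the adjacent C5. It must be para-selective with respect to the silyloxy group, formyl-endo, and face-selective.

8 ⇒ 7 ⇒ 5 + 6. The O–Si bond and the C=C bond of the enone are cut (enol silylation, Wittig). Both are routine; the alkene must be E so that the C5 side chain sits "outside" in the cycloaddition.

## Other disconnections considered

Alternative 1: The cut is C9–C20, with the aryl carbon originally bonded to C10 of an abietane. The forward key step would be a cationic 1,2-aryl shift triggered by a leaving group on C20, which enlarges ring B and ends by loss of a C20 proton to give A2 with C10=C20 in place. In its favour: podocarpic acid A1 supplies C4, C5 and the C19 acid in the correct absolute configuration, so no asymmetric catalysis is needed. On this point it is better than the chosen plan. The rearrangement also delivers the C10=C20 alkene directly, where the chosen plan needs a separate tautomerisation (steps 21–22), again a point for the alternative. The C7 ketone of A2 offers a direct path to the C6=C7 enol lactone by reduction and dehydration. Against it here: A1 has an unfunctionalised angular C20 methyl that must be oxidised, no oxygen at C1, C11 or C14, and no isopropyl group. A2 still lacks the C1 hydroxyl and the C14 oxygen. A late, stereoselective C1 hydroxylation next to the doubly allylic C5–H is the weakest point, and the ring-C oxidation pattern must be built by several arene substitutions and oxidations. Mechanistically the cationic shift competes with simple elimination and with migration of other groups; the pericyclic cascade of the chosen plan has no such branching. In step count the chiral-pool start saves the early steps but the oxidation-state repairs would probably consume the saving; overall the two are judged comparable, with the chosen plan more certain at C1.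

Alternative 2: The cuts are C5–C10 and C6–C7, made in one intramolecular enone–alkene [2+2] photocycloaddition that closes ring A and a cyclobutane to give A3; fragmentation of the strained C7–C10 bond would then expand the five-membered ring to ring B. In its favour: two C–C bonds and ring A form in one step, ring C arrives fully oxygenated, and the lactone is present from the start, so no late lactonisation is needed. In bonds formed per step it is better than the chosen plan, and in delivering ring C complete it is its equal. Against it here: the photosubstrate needs an enantiopure butenolide with the quaternary C4 and a tether carrying C1, which is no easier than the ring-A building block of the chosen plan. The facial and straight/crossed selectivity of the cycloaddition rests on the tether alone. The fragmentation must break C7–C10 and not another cyclobutane bond. A3 also carries a C20 ketone, a saturated lactone at C6 and three methyl ethers, so C10=C20, C6=C7 and the hydroxyquinone all remain to be made. The chosen plan has the same two alkenes to install but not the C20 deoxygenation. Step economy is judged similar; the chosen plan has fewer selectivity questions in its key step.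

Alternative 3: The cuts are C8–C7 and C9–C20, made by insertion of an aryne into the C7–C20 bond of a ring-A-fused cyclopentanone β-ketoester, which expands that ring to ring B and gives A4. In its favour: it is convergent and a known reaction class. The inherent bias of a 3-alkoxyaryne (carbon nucleophile adds distal to the alkoxy group, the aryl anion then acylates) matches the required orientation, so its regiocontrol is the equal of the squarate route. Against it here: A4 carries a C7 ester that must be excised, a C20 ketone that must be converted into C10=C20, no oxygen at C6 and no oxygen at C14. That is four redox or excision corrections on ring B and ring C after the key step, against two alkene installations in the chosen plan. The bicyclic ketoester needs the same C1, C4, C5 stereotriad as the ring-A/B unit of the chosen plan, so the stereochemical burden is equal. The fully substituted aryne precursor adds steps that the squarate avoids. On step economy the chosen plan is judged somewhat better, on convergency the two are equal.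

Key step: step 20

Assumptions and remarks:
- Icetexane numbering is used for all intermediates (C18 = 4α-CH3, C19 = 4β-carboxyl carbon). "AB bicycle" means the trans-fused ring A (C1–C5, C10)/ring B (C5–C10, C20) unit carrying 4α-CH3, 4β-CO2tBu, 1β-OTBS and the C6 ethylene ketal.
- A CIP check of 29 and 31 against 37 gives consistent descriptors (1R,4S,5R; 10R, trans ring fusion); no stereochemical correction is needed, and C10 is erased in step 22.
- The design changes relative to the simplest reading of the plan are: the C8=C9 position is fixed by construction (steps 15–17) and not by enolising a cyclic C9 ketone; the alkenyllithium comes from a stannane; C10=C20 is installed before the enol lactone.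
- In step 4 the (S)-configured oxazaborolidinium salt is assumed to shield the enal face that leads to (1S,2R)-10; if the sense is the opposite, the (R)-catalyst is used and nothing else changes.
- 20 (C6 epimers) and 29 (carbinol epimers) are carried as mixtures, because these centres are erased in steps 12 and 20.

## Route

Step 1
Reactants: 1 diisopropyl squarate; 2 isopropylmagnesium chloride
Product: 4 3-isopropoxy-4-isopropylcyclobut-3-ene-1,2-dione, via carbinol adduct 3 (not isolated)
Conditions: 2 (1.05 equiv), THF, −78 °C; aq NH4Cl; crude 3, conc. HCl (cat.), CH2Cl2, rt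
Reagents that add atoms: none
Why: 1,2-Addition of the Grignard reagent to one squarate carbonyl, then acid-induced allylic transposition with loss of isopropanol (the standard squarate mono-alkylation) should give 4; low temperature and one equivalent prevent a second addition.

Step 2
Reactants: 5 2-[(4-methoxybenzyl)oxy]acetaldehyde; 6 1-(triphenylphosphoranylidene)propan-2-one
Product: 7 (E)-5-[(4-methoxybenzyl)oxy]pent-3-en-2-one
Conditions: CH2Cl2, rt
Reagents that add atoms: none
Why: Wittig olefination with a stabilised ylide, which should give the E enone.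

Step 3
Reactants: 7
Product: 8 (E)-triisopropyl({5-[(4-methoxybenzyl)oxy]penta-1,3-dien-2-yl}oxy)silane
Conditions: LDA, THF, −78 °C; TIPSOTf, −78 → 0 °C
Reagents that add atoms: triisopropylsilyl trifluoromethanesulfonate, CC(C)[Si](OS(=O)(=O)C(F)(F)F)(C(C)C)C(C)C
Why: Kinetic α′-deprotonation of the methyl ketone gives the cross-conjugated enolate, and O-silylation should deliver the 2-silyloxydiene with the E alkene intact.

Step 4
Reactants: 8; 9 methacrolein
Product: 10 (1S,2R)-2-{[(4-methoxybenzyl)oxy]methyl}-1-methyl-4-(triisopropylsilyloxy)cyclohex-3-ene-1-carbaldehyde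
Conditions: (S)-o-tolyl-oxazaborolidine (from (S)-α,α-diphenylprolinol)·HNTf2 (20 mol%), CH2Cl2, −78 → −40 °C
Reagents that add atoms: none
Why: Enantioselective Lewis acid-catalysed Diels–Alder reaction of an α-substituted enal with a 1-substituted 3-silyloxydiene; the silyloxy group directs the formyl-bearing carbon para to it (bonds C4–C5 and C2–C3). The formyl-endo transition state places CHO cis to the C5 side chain, and the catalyst blocks one face of the s-trans enal, which together set C4 (S) and C5 (R).

Step 5
Reactants: 10
Product: 11 (1S,2R)-2-{[(4-methoxybenzyl)oxy]methyl}-1-methyl-4-(triisopropylsilyloxy)cyclohex-3-ene-1-carboxylic acid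
Conditions: NaClO2, NaH2PO4, 2-methyl-2-butene, tBuOH/H2O, 0 °C
Reagents that add atoms: sodium chlorite, [Na+].[O-]Cl=O
Why: Pinnick oxidation of the neopentyl aldehyde; the alkene scavenger removes hypochlorite before it can attack the hindered enol silane.

Step 6
Reactants: 11
Product: 12 tert-butyl (1S,2R)-2-{[(4-methoxybenzyl)oxy]methyl}-1-methyl-4-(triisopropylsilyloxy)cyclohex-3-ene-1-carboxylate
Conditions: DMF di-tert-butyl acetal, toluene, 80 °C
Reagents that add atoms: N,N-dimethylformamide di-tert-butyl acetal, CN(C)C(OC(C)(C)C)OC(C)(C)C
Why: Esterification by O-alkylation of the carboxylate under neutral conditions works for hindered acids because the acyl carbon is not attacked, and it spares the enol silane.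

Step 7
Reactants: 12; 13 propargyl bromide
Product: 14 tert-butyl (1S,2R,3R)-2-{[(4-methoxybenzyl)oxy]methyl}-1-methyl-4-oxo-3-(prop-2-yn-1-yl)cyclohexane-1-carboxylate
Conditions: TASF, THF, −78 → 0 °C
Reagents that add atoms: none
Why: Fluoride cleaves the enol silane to an enolate whose position (C1=C10) was fixed by the cycloaddition, so C-alkylation should occur only at C10 (regiospecific enolate alkylation). The electrophile enters anti to the C5 side chain, and the epimerisable centre also rests in the diequatorial trans arrangement (icetexane 10R).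

Step 8
Reactants: 14
Product: 15 tert-butyl (1S,2R,3R,4R)-4-hydroxy-2-{[(4-methoxybenzyl)oxy]methyl}-1-methyl-3-(prop-2-yn-1-yl)cyclohexane-1-carboxylate
Conditions: NaBH4, MeOH/THF, −20 °C
Reagents that add atoms: none
Why: The small hydride attacks the chair ketone along the axial α trajectory, which is flanked only by hydrogens, and should give the equatorial 1β-alcohol (icetexane 1R) trans to the C10 side chain; ester and alkyne are inert.

Step 9
Reactants: 15
Product: 16 tert-butyl (1S,2R,3R,4R)-4-(tert-butyldimethylsilyloxy)-2-{[(4-methoxybenzyl)oxy]methyl}-1-methyl-3-(prop-2-yn-1-yl)cyclohexane-1-carboxylate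
Conditions: TBSOTf, 2,6-lutidine, CH2Cl2, 0 °C
Reagents that add atoms: tert-butyldimethylsilyl trifluoromethanesulfonate, CC(C)(C)[Si](C)(C)OS(=O)(=O)C(F)(F)F
Why: Silylation of a secondary alcohol with the silyl triflate; the ether must last until the end so that C1–OH cannot lactonise onto C19.

Step 10
Reactants: 16
Product: 17 tert-butyl (1S,2R,3R,4R)-4-(tert-butyldimethylsilyloxy)-2-(hydroxymethyl)-1-methyl-3-(prop-2-yn-1-yl)cyclohexane-1-carboxylate
Conditions: DDQ, CH2Cl2/pH 7 buffer, 0 °C → rt
Reagents that add atoms: none
Why: Oxidative cleavage of the 4-methoxybenzyl ether leaves the silyl ether, alkyne and tert-butyl ester untouched; the buffer keeps the γ-hydroxy ester from lactonising.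

Step 11
Reactants: 17; 18 allylmagnesium bromide
Product: 20 tert-butyl (1S,2R,3R,4R)-4-(tert-butyldimethylsilyloxy)-2-(1-hydroxybut-3-en-1-yl)-1-methyl-3-(prop-2-yn-1-yl)cyclohexane-1-carboxylate (both carbinol epimers), via C6 aldehyde 19 (not isolated)
Conditions: (COCl)2, DMSO, CH2Cl2, −78 °C; Et3N; then 18 (3 equiv), THF, −78 °C; aq NH4Cl
Reagents that add atoms: none
Why: Swern oxidation followed by Grignard addition in the same flask forms the C6–C7 bond without isolating the α-branched aldehyde. The new C6 carbinol centre is not controlled and need not be, since it is oxidised in step 12.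

Step 12
Reactants: 20
Product: 21 tert-butyl (1S,2R,3R,4R)-2-(but-3-enoyl)-4-(tert-butyldimethylsilyloxy)-1-methyl-3-(prop-2-yn-1-yl)cyclohexane-1-carboxylate
Conditions: Dess–Martin periodinane, NaHCO3, CH2Cl2, 0 °C → rt
Reagents that add atoms: none
Why: Buffered Dess–Martin oxidation gives the β,γ-unsaturated ketone without conjugation and removes the lactonisation-prone γ-hydroxy ester; C5 stays in its equatorial configuration.

Step 13
Reactants: 21
Product: 22 tert-butyl (1S,2R,3R,4R)-2-(2-allyl-1,3-dioxolan-2-yl)-4-(tert-butyldimethylsilyloxy)-1-methyl-3-(prop-2-yn-1-yl)cyclohexane-1-carboxylate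
Conditions: TMSOCH2CH2OTMS, TMSOTf (5 mol%), CH2Cl2, −78 → −20 °C; pyridine
Reagents that add atoms: 1,2-bis(trimethylsilyloxy)ethane, C[Si](C)(C)OCCO[Si](C)(C)C
Why: Aprotic ketalisation with the bis-silyl glycol and catalytic silyl triflate at low temperature should convert the hindered ketone into the dioxolane without migration of the β,γ double bond or loss of the tert-butyl ester.

Step 14
Reactants: 22
Product: 23 tert-butyl (1S,2R,3R,4R)-2-(2-allyl-1,3-dioxolan-2-yl)-4-(tert-butyldimethylsilyloxy)-1-methyl-3-(2-oxopropyl)cyclohexane-1-carboxylate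
Conditions: (IPr)AuCl/AgSbF6 (2 mol%), 1,4-dioxane/H2O, 60 °C
Reagents that add atoms: water, O
Why: Markovnikov hydration of the terminal alkyne under acid-free cationic gold catalysis should give the methyl ketone; the terminal alkene is not activated, and ketal and silyl ether are expected to survive the neutral medium.

Step 15
Reactants: 23
Product: 24 tert-butyl (1S,2R,3R,4R)-2-(2-allyl-1,3-dioxolan-2-yl)-4-(tert-butyldimethylsilyloxy)-1-methyl-3-[2-(triethylsilyloxy)prop-2-en-1-yl]cyclohexane-1-carboxylate
Conditions: LDA, THF, −78 °C; TESCl
Reagents that add atoms: chlorotriethylsilane, CC[Si](Cl)(CC)CC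
Why: Kinetic deprotonation takes the methyl hydrogen (the C20 methylene is β-branched, and no other enolisable carbonyl is present). O-silylation gives the terminal enol silane, which fixes the later ring double bond between C8 and C9.

Step 16
Reactants: 24
Product: 25 9-(triethylsilyloxy)-Δ8 AB bicycle (1R,4S,5R,10R)
Conditions: Grubbs second-generation catalyst (10 mol%), toluene (2 mM), 80 °C
Reagents that add atoms: none
Why: Ring-closing metathesis between the allyl group and the 1,1-disubstituted enol silane, a known pairing for cyclic silyl enol ethers, should close the seven-membered ring B with C8=C9 in place by construction; high dilution suppresses dimerisation.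

Step 17
Reactants: 25
Product: 26 9-(trifluoromethanesulfonyloxy)-Δ8 AB bicycle (1R,4S,5R,10R)
Conditions: CsF, PhNTf2, DME, rt
Reagents that add atoms: N-phenylbis(trifluoromethanesulfonimide), O=S(=O)(N(c1ccccc1)S(=O)(=O)C(F)(F)F)C(F)(F)F
Why: Fluoride unmasks the enolate in the presence of the triflating agent, so O-triflation outruns proton transfer and the C8=C9 position is retained (enol silane to enol triflate exchange).

Step 18
Reactants: 26
Product: 27 9-(trimethylstannyl)-Δ8 AB bicycle (1R,4S,5R,10R)
Conditions: Pd(PPh3)4 (5 mol%), (Me3Sn)2, LiCl, THF, 65 °C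
Reagents that add atoms: hexamethylditin, C[Sn](C)(C)[Sn](C)(C)C
Why: Palladium-catalysed stannylation of an enol triflate with a distannane is a standard route to cycloalkenylstannanes and does not move the double bond.

Step 19
Reactants: 27; 4
Product: 29 4-hydroxy-3-isopropoxy-2-isopropyl-4-(Δ8 AB bicycle-9-yl)cyclobut-2-en-1-one (both carbinol epimers), via alkenyllithium 28 (not isolated)
Conditions: MeLi, THF, −78 °C; then added to 4 (1.3 equiv), THF, −78 °C; aq NH4Cl
Reagents that add atoms: none
Why: Tin–lithium exchange gives the C9 alkenyllithium, which adds 1,2 to the carbonyl of 4 next to the alkoxy-bearing carbon (the other carbonyl is a deactivated vinylogous ester). The tert-butyl ester on the quaternary carbon should survive at −78 °C.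

Step 20
Reactants: 29
Product: 31 12-isopropoxy-13-isopropyl-11,14-hydroquinone fused at C8–C9 to the AB bicycle (1R,4S,5R,10R), via dienylketene 30 (not isolated)
Conditions: toluene (degassed, 0.01 M), 110 °C, Ar
Reagents that add atoms: none
Why: Heating breaks the C11–C14 bond of the cyclobutenone in a conrotatory 4π ring opening in which the donor hydroxyl turns outward, so the C9 alkenyl group ends up cis to the ketene arm in dienylketene 30. A thermal disrotatory 6π electrocyclisation then joins the ketene carbon C14 to C8 and closes ring C as a cyclohexa-2,4-dienone, and enolisation of the C8 hydrogen gives the aromatic hydroquinone. The closest known reaction type is the thermal ring expansion of 4-alkenyl- and 4-aryl-4-hydroxycyclobutenones to hydroquinones (squarate benzannulation). No stereocentre is formed; the carbinol centre is destroyed, so both epimers of 29 converge, and C1, C4, C5 and C10 are untouched under neutral conditions. The step needs one regiochemical outcome, fusion of ring C at C8–C9. It is secured because only the C8=C9 double bond is conjugated with C11 (C20 is sp3), and the O/isopropyl pattern is fixed because isopropyl and isopropoxy already sit on the carbons that become C13 and C12. Ketal, tert-butyl ester and silyl ether are spectators.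

Step 21
Reactants: 31
Product: 32 12-isopropoxy-13-isopropyl-11,14-quinone fused at C8–C9 to the AB bicycle (1R,4S,5R,10R)
Conditions: Ag2O, MgSO4, Et2O, rt
Reagents that add atoms: none
Why: Neutral two-electron oxidation of the air-sensitive hydroquinone removes the free C14 phenol before any acid is used, which closes off benzofuran formation with the masked C6 ketone.

Step 22
Reactants: 32
Product: 34 10(20)-ene 12-isopropoxy-11,14-quinone with C6 ketal and C19 tert-butyl ester (1R,4S,5R), via vinylhydroquinone 33 (not isolated)
Conditions: DBU (0.3 equiv), toluene (degassed), 50 °C; AcOH; then Ag2O, rt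
Reagents that add atoms: none
Why: Base-mediated tautomerisation of an alkylquinone through its o-quinone methide: γ-deprotonation at C20, then at C10, should give the aromatic hydroquinone with C10=C20, which is reoxidised after the base is neutralised. The C7 quinone methide is a dead end because C6 carries no hydrogen, and the isopropyl methine is poorly aligned; C10 loses its stereocentre as intended.

Step 23
Reactants: 34
Product: 36 1-O-(tert-butyldimethylsilyl) derivative of the target (1R,4S,5R), via keto acid 35 (not isolated)
Conditions: TFA/H2O/CH2Cl2, 0 °C → rt; evaporate; TFAA, CH2Cl2, 0 °C → rt; pH 7 buffer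
Reagents that add atoms: water, O
Why: Aqueous acid should cleave the tert-butyl ester, hydrolyse the dioxolane and hydrolyse the isopropyl vinylogous ester by addition–elimination; the anhydride then dehydrates the γ-keto acid (pseudo-acid) to the enol lactone. C7, flanked by the quinone and the ketone, enolises far more readily than C5, and only the cis C19/C6 arrangement can close the five-membered lactone, so C5 keeps its configuration.

Step 24
Reactants: 36
Product: 37 target
Conditions: HF·pyridine, THF/pyridine, 0 °C → rt
Reagents that add atoms: none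
Why: Buffered fluoride desilylation is non-basic and non-nucleophilic toward the enol lactone and should free the allylic 1β-alcohol without touching the doubly allylic C5–H.

## Compound list

1 | diisopropyl squarate (3,4-diisopropoxycyclobut-3-ene-1,2-dione) | CC(C)OC1=C(OC(C)C)C(=O)C1=O | starting material
2 | isopropylmagnesium chloride | CC(C)[Mg]Cl | starting material
3 | 4-hydroxy-2,3-diisopropoxy-4-isopropylcyclobut-2-en-1-one | CC(C)OC1=C(OC(C)C)C(O)(C(C)C)C1=O | intermediate
4 | 3-isopropoxy-4-isopropylcyclobut-3-ene-1,2-dione | CC(C)OC1=C(C(C)C)C(=O)C1=O | intermediate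
5 | 2-[(4-methoxybenzyl)oxy]acetaldehyde | COc1ccc(COCC=O)cc1 | starting material
6 | 1-(triphenylphosphoranylidene)propan-2-one | CC(=O)C=P(c1ccccc1)(c1ccccc1)c1ccccc1 | starting material
7 | (E)-5-[(4-methoxybenzyl)oxy]pent-3-en-2-one | CC(=O)/C=C/COCc1ccc(OC)cc1 | intermediate
8 | (E)-triisopropyl({5-[(4-methoxybenzyl)oxy]penta-1,3-dien-2-yl}oxy)silane | C=C(O[Si](C(C)C)(C(C)C)C(C)C)/C=C/COCc1ccc(OC)cc1 | intermediate
9 | methacrolein | CC(=C)C=O | starting material
10 | (1S,2R)-2-{[(4-methoxybenzyl)oxy]methyl}-1-methyl-4-(triisopropylsilyloxy)cyclohex-3-ene-1-carbaldehyde | COc1ccc(COC[C@@H]2C=C(O[Si](C(C)C)(C(C)C)C(C)C)CC[C@]2(C)C=O)cc1 | intermediate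
11 | (1S,2R)-2-{[(4-methoxybenzyl)oxy]methyl}-1-methyl-4-(triisopropylsilyloxy)cyclohex-3-ene-1-carboxylic acid | COc1ccc(COC[C@@H]2C=C(O[Si](C(C)C)(C(C)C)C(C)C)CC[C@]2(C)C(=O)O)cc1 | intermediate
12 | tert-butyl (1S,2R)-2-{[(4-methoxybenzyl)oxy]methyl}-1-methyl-4-(triisopropylsilyloxy)cyclohex-3-ene-1-carboxylate | COc1ccc(COC[C@@H]2C=C(O[Si](C(C)C)(C(C)C)C(C)C)CC[C@]2(C)C(=O)OC(C)(C)C)cc1 | intermediate
13 | propargyl bromide (3-bromoprop-1-yne) | BrCC#C | starting material
14 | tert-butyl (1S,2R,3R)-2-{[(4-methoxybenzyl)oxy]methyl}-1-methyl-4-oxo-3-(prop-2-yn-1-yl)cyclohexane-1-carboxylate | COc1ccc(COC[C@@H]2[C@@H](CC#C)C(=O)CC[C@]2(C)C(=O)OC(C)(C)C)cc1 | intermediate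
15 | tert-butyl (1S,2R,3R,4R)-4-hydroxy-2-{[(4-methoxybenzyl)oxy]methyl}-1-methyl-3-(prop-2-yn-1-yl)cyclohexane-1-carboxylate | COc1ccc(COC[C@@H]2[C@@H](CC#C)[C@H](O)CC[C@]2(C)C(=O)OC(C)(C)C)cc1 | intermediate
16 | tert-butyl (1S,2R,3R,4R)-4-(tert-butyldimethylsilyloxy)-2-{[(4-methoxybenzyl)oxy]methyl}-1-methyl-3-(prop-2-yn-1-yl)cyclohexane-1-carboxylate | COc1ccc(COC[C@@H]2[C@@H](CC#C)[C@H](O[Si](C)(C)C(C)(C)C)CC[C@]2(C)C(=O)OC(C)(C)C)cc1 | intermediate
17 | tert-butyl (1S,2R,3R,4R)-4-(tert-butyldimethylsilyloxy)-2-(hydroxymethyl)-1-methyl-3-(prop-2-yn-1-yl)cyclohexane-1-carboxylate | OC[C@@H]1[C@@H](CC#C)[C@H](O[Si](C)(C)C(C)(C)C)CC[C@]1(C)C(=O)OC(C)(C)C | intermediate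
18 | allylmagnesium bromide | C=CC[Mg]Br | starting material
19 | tert-butyl (1S,2R,3R,4R)-4-(tert-butyldimethylsilyloxy)-2-formyl-1-methyl-3-(prop-2-yn-1-yl)cyclohexane-1-carboxylate | O=C[C@@H]1[C@@H](CC#C)[C@H](O[Si](C)(C)C(C)(C)C)CC[C@]1(C)C(=O)OC(C)(C)C | intermediate
20 | tert-butyl (1S,2R,3R,4R)-4-(tert-butyldimethylsilyloxy)-2-(1-hydroxybut-3-en-1-yl)-1-methyl-3-(prop-2-yn-1-yl)cyclohexane-1-carboxylate, both carbinol epimers | C=CCC(O)[C@@H]1[C@@H](CC#C)[C@H](O[Si](C)(C)C(C)(C)C)CC[C@]1(C)C(=O)OC(C)(C)C | intermediate
21 | tert-butyl (1S,2R,3R,4R)-2-(but-3-enoyl)-4-(tert-butyldimethylsilyloxy)-1-methyl-3-(prop-2-yn-1-yl)cyclohexane-1-carboxylate | C=CCC(=O)[C@@H]1[C@@H](CC#C)[C@H](O[Si](C)(C)C(C)(C)C)CC[C@]1(C)C(=O)OC(C)(C)C | intermediate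
22 | tert-butyl (1S,2R,3R,4R)-2-(2-allyl-1,3-dioxolan-2-yl)-4-(tert-butyldimethylsilyloxy)-1-methyl-3-(prop-2-yn-1-yl)cyclohexane-1-carboxylate | C=CCC1(OCCO1)[C@@H]2[C@@H](CC#C)[C@H](O[Si](C)(C)C(C)(C)C)CC[C@]2(C)C(=O)OC(C)(C)C | intermediate
23 | tert-butyl (1S,2R,3R,4R)-2-(2-allyl-1,3-dioxolan-2-yl)-4-(tert-butyldimethylsilyloxy)-1-methyl-3-(2-oxopropyl)cyclohexane-1-carboxylate | C=CCC1(OCCO1)[C@@H]2[C@@H](CC(C)=O)[C@H](O[Si](C)(C)C(C)(C)C)CC[C@]2(C)C(=O)OC(C)(C)C | intermediate
24 | tert-butyl (1S,2R,3R,4R)-2-(2-allyl-1,3-dioxolan-2-yl)-4-(tert-butyldimethylsilyloxy)-1-methyl-3-[2-(triethylsilyloxy)prop-2-en-1-yl]cyclohexane-1-carboxylate | C=CCC1(OCCO1)[C@@H]2[C@@H](CC(=C)O[Si](CC)(CC)CC)[C@H](O[Si](C)(C)C(C)(C)C)CC[C@]2(C)C(=O)OC(C)(C)C | intermediate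
25 | AB bicycle enol silane: 9-(triethylsilyloxy), C8=C9, 6,6-ethylenedioxy, 1β-OTBS, 4α-methyl, 4β-CO2tBu, trans-fused (1R,4S,5R,10R) | CC[Si](CC)(CC)OC2=CCC3(OCCO3)[C@@H]4[C@@H](C2)[C@H](O[Si](C)(C)C(C)(C)C)CC[C@]4(C)C(=O)OC(C)(C)C | intermediate
26 | AB bicycle enol triflate: 9-(trifluoromethanesulfonyloxy), C8=C9 (1R,4S,5R,10R) | O=S(=O)(OC2=CCC3(OCCO3)[C@@H]4[C@@H](C2)[C@H](O[Si](C)(C)C(C)(C)C)CC[C@]4(C)C(=O)OC(C)(C)C)C(F)(F)F | intermediate
27 | AB bicycle alkenylstannane: 9-(trimethylstannyl), C8=C9 (1R,4S,5R,10R) | C[Sn](C)(C)C2=CCC3(OCCO3)[C@@H]4[C@@H](C2)[C@H](O[Si](C)(C)C(C)(C)C)CC[C@]4(C)C(=O)OC(C)(C)C | intermediate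
28 | AB bicycle alkenyllithium: 9-lithio, C8=C9 (1R,4S,5R,10R) | [Li]C2=CCC3(OCCO3)[C@@H]4[C@@H](C2)[C@H](O[Si](C)(C)C(C)(C)C)CC[C@]4(C)C(=O)OC(C)(C)C | intermediate
29 | 4-hydroxy-3-isopropoxy-2-isopropyl-4-(AB bicycle-9-yl)cyclobut-2-en-1-one, C8=C9, both carbinol epimers (1R,4S,5R,10R) | CC(C)C1=C(OC(C)C)C(O)(C2=CCC3(OCCO3)[C@@H]4[C@@H](C2)[C@H](O[Si](C)(C)C(C)(C)C)CC[C@]4(C)C(=O)OC(C)(C)C)C1=O | intermediate
30 | dienylketene from ring opening of 29 (C14 ketene carbon; C11 enol; C9 alkenyl cis to the ketene arm) | O=C=C(C(C)C)/C(OC(C)C)=C(/O)C2=CCC3(OCCO3)[C@@H]4[C@@H](C2)[C@H](O[Si](C)(C)C(C)(C)C)CC[C@]4(C)C(=O)OC(C)(C)C | intermediate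
31 | 12-isopropoxy-13-isopropyl-11,14-hydroquinone fused at C8–C9 to the AB bicycle (C7H2, C20H2; 1R,4S,5R,10R) | CC(C)c1c(OC(C)C)c(O)c2c(c1O)CC3(OCCO3)[C@@H]4[C@@H](C2)[C@H](O[Si](C)(C)C(C)(C)C)CC[C@]4(C)C(=O)OC(C)(C)C | intermediate
32 | 12-isopropoxy-13-isopropyl-11,14-quinone fused at C8–C9 to the AB bicycle (1R,4S,5R,10R) | CC(C)C1=C(OC(C)C)C(=O)C2=C(C1=O)CC3(OCCO3)[C@@H]4[C@@H](C2)[C@H](O[Si](C)(C)C(C)(C)C)CC[C@]4(C)C(=O)OC(C)(C)C | intermediate
33 | 10(20)-ene 12-isopropoxy-11,14-hydroquinone with C6 ketal, 1β-OTBS, C19 tert-butyl ester (1R,4S,5R) | CC(C)c1c(OC(C)C)c(O)c2c(c1O)CC3(OCCO3)[C@@H]4C(=C2)[C@H](O[Si](C)(C)C(C)(C)C)CC[C@]4(C)C(=O)OC(C)(C)C | intermediate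
34 | 10(20)-ene 12-isopropoxy-11,14-quinone with C6 ketal, 1β-OTBS, C19 tert-butyl ester (1R,4S,5R) | CC(C)C1=C(OC(C)C)C(=O)C2=C(C1=O)CC3(OCCO3)[C@@H]4C(=C2)[C@H](O[Si](C)(C)C(C)(C)C)CC[C@]4(C)C(=O)OC(C)(C)C | intermediate
35 | keto acid: 12-hydroxy-6-oxo-10(20)-ene 11,14-quinone 19-oic acid, 1β-OTBS (1R,4S,5R); in equilibrium with its lactol form | CC(C)C1=C(O)C(=O)C2=C(C1=O)CC(=O)[C@@H]3C(=C2)[C@H](O[Si](C)(C)C(C)(C)C)CC[C@]3(C)C(=O)O | intermediate
36 | 1-O-(tert-butyldimethylsilyl) derivative of the target (1R,4S,5R) | CC(C)C1=C(O)C(=O)C2=C(C=C3OC(=O)[C@@]4(C)CC[C@@H](O[Si](C)(C)C(C)(C)C)C(=C2)[C@@H]34)C1=O | intermediate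
37 | target (1R,4S,5R) | CC(C)C1=C(O)C(=O)C2=C(C=C3OC(=O)[C@@]4(C)CC[C@@H](O)C(=C2)[C@@H]34)C1=O | target

## Step count and least certain steps

Total step count: 24 (one step for the squarate partner 4, 23 in the main line). Longest linear sequence: 23 steps (steps 2–24, from 5 and 6).

Step 20 (key step). The most likely failure is capture of the ketene by the carbinol oxygen (furanone formation), if ring opening is not fully outward-selective or if closure onto the crowded trisubstituted C8=C9 bond is slow; adventitious air oxidation during isolation is a lesser issue. Fallback: 29 would be silylated on the tertiary hydroxyl (TMSOTf, Et3N) to the trimethylsilyl ether F1, which cannot lactonise and still rotates its oxygen outward. Thermolysis in toluene should give the mono-silylated hydroquinone F2 (C11–OTMS, C14–OH). Mild methanolysis of the aryl silyl ether (K2CO3, MeOH) and Ag2O oxidation would then return to the route at 32.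

Step 22. The most likely failure is preferential and unproductive deprotonation at C7. Its conjugate base is stabilised through the C11 carbonyl, which is not part of the vinylogous ester, so the C7 quinone methide may dominate and be consumed by dimerisation or ketal opening before the C20 pathway aromatises. Intermolecular trapping of the C20 methide is a second risk. Fallback: hydroquinone 31 would be O-methylated (NaH, MeI, DMF) to the 11,14-dimethyl ether F3. DDQ would then abstract hydride at C20 (a C7 cation is destabilised by the adjacent ketal) and give the C10=C20 styrene F4 by benzylic dehydrogenation. Oxidative demethylation with ceric ammonium nitrate at 0 °C would return to the route at 34.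

Step 23. Three things may go wrong: incomplete hydrolysis of the isopropyl vinylogous ester; loss of the silyl ether followed by bridged lactonisation of C1–OH onto C19; and enolisation of the C6 ketone toward C5 (now allylic), leading to the isomeric ring-fused butenolide or to C5 epimerisation. Fallback, a change of order: the acid/anhydride sequence would be applied to 32, before C10=C20 exists. C7 is then the only activated position and C1–OSi is not allylic, so the product should be the enol lactone hydroxyquinone F5 with saturated C10–C20. Acid-catalysed quinone-to-alkenylhydroquinone tautomerisation (TsOH, toluene, 80 °C, Ar) would give the hydroquinone F6, and Ag2O would return to the route at 36. If only the isopropyl group resists, BCl3 at −78 °C is the reagent of choice for that ether.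

Step 16. The likely failure is slow closure onto the 1,1-disubstituted, electron-rich enol silane: the catalyst rests as an unreactive alkoxy-carbene, the allyl group dimerises, or the enol silane hydrolyses. Fallback without metathesis, starting from 23: phosphorylation of the kinetic enolate with diethyl chlorophosphate and LDA-induced 1,3-migration would give the β-ketophosphonate F7. Ruthenium hydride isomerisation of the allyl group would give the propenyl ketal F8, and ozonolysis the non-enolisable C7 aldehyde F9. An intramolecular Horner–Wadsworth–Emmons reaction (LiCl, iPr2NEt) would close ring B as the cycloheptenone F10 (C9 ketone, C7=C8). Conjugate reduction with L-Selectride and trapping of the resulting C8=C9 enolate with PhNTf2 would return to the route at 26.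

Step 4. The likely failures are insufficient face or endo selectivity with this diene, or protodesilylation of the diene by the strongly acidic catalyst. Fallback by resolution, starting from 8 and 9: the cycloaddition would be run with an achiral Lewis acid (Me2AlCl, CH2Cl2, −78 °C) to give 10 as the racemate, which is oxidised as in step 5 to racemic 11. The acid is resolved by crystallisation of its 1-phenylethylammonium salt F11 (the amine enantiomer is chosen so that the salt of the (1S,2R)-acid crystallises). Acidification with citric acid would return to the route at 11.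

## Further compounds

F1 | step 20 | O-trimethylsilyl ether of 29 | CC(C)C1=C(OC(C)C)C(O[Si](C)(C)C)(C2=CCC3(OCCO3)[C@@H]4[C@@H](C2)[C@H](O[Si](C)(C)C(C)(C)C)CC[C@]4(C)C(=O)OC(C)(C)C)C1=O
F2 | step 20 | 11-O-trimethylsilyl ether of hydroquinone 31 | CC(C)c1c(OC(C)C)c(O[Si](C)(C)C)c2c(c1O)CC3(OCCO3)[C@@H]4[C@@H](C2)[C@H](O[Si](C)(C)C(C)(C)C)CC[C@]4(C)C(=O)OC(C)(C)C
F3 | step 22 | 11,14-di-O-methyl ether of hydroquinone 31 | CC(C)c1c(OC(C)C)c(OC)c2c(c1OC)CC3(OCCO3)[C@@H]4[C@@H](C2)[C@H](O[Si](C)(C)C(C)(C)C)CC[C@]4(C)C(=O)OC(C)(C)C
F4 | step 22 | 10(20)-ene 11,14-dimethoxy arene (dehydrogenated F3) | CC(C)c1c(OC(C)C)c(OC)c2c(c1OC)CC3(OCCO3)[C@@H]4C(=C2)[C@H](O[Si](C)(C)C(C)(C)C)CC[C@]4(C)C(=O)OC(C)(C)C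
F5 | step 23 | 1-O-TBS-10,20-dihydro derivative of the target (enol lactone hydroxyquinone, 10R) | CC(C)C1=C(O)C(=O)C2=C(C=C3OC(=O)[C@@]4(C)CC[C@@H](O[Si](C)(C)C(C)(C)C)[C@H](C2)[C@@H]34)C1=O
F6 | step 23 | hydroquinone of 36 (11,12,14-trihydroxy arene with C6=C7 enol lactone and C10=C20) | CC(C)c1c(O)c(O)c2c(c1O)C=C3OC(=O)[C@@]4(C)CC[C@@H](O[Si](C)(C)C(C)(C)C)C(=C2)[C@@H]34
F7 | step 16 | β-ketophosphonate from 23: 3-[3-(diethoxyphosphoryl)-2-oxopropyl] analogue | C=CCC1(OCCO1)[C@@H]2[C@@H](CC(=O)CP(=O)(OCC)OCC)[C@H](O[Si](C)(C)C(C)(C)C)CC[C@]2(C)C(=O)OC(C)(C)C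
F8 | step 16 | (E)-propenyl ketal isomer of F7 | C/C=C/C1(OCCO1)[C@@H]2[C@@H](CC(=O)CP(=O)(OCC)OCC)[C@H](O[Si](C)(C)C(C)(C)C)CC[C@]2(C)C(=O)OC(C)(C)C
F9 | step 16 | C7 aldehyde: 2-(2-formyl-1,3-dioxolan-2-yl) β-ketophosphonate | O=CC1(OCCO1)[C@@H]2[C@@H](CC(=O)CP(=O)(OCC)OCC)[C@H](O[Si](C)(C)C(C)(C)C)CC[C@]2(C)C(=O)OC(C)(C)C
F10 | step 16 | AB bicycle cycloheptenone: 9-oxo, C7=C8, 6,6-ethylenedioxy (1R,4S,5R,10R) | O=C2C=CC3(OCCO3)[C@@H]4[C@@H](C2)[C@H](O[Si](C)(C)C(C)(C)C)CC[C@]4(C)C(=O)OC(C)(C)C
F11 | step 4 | 1-phenylethylammonium salt of 11 (amine stereochemistry not shown) | COc1ccc(COC[C@@H]2C=C(O[Si](C(C)C)(C(C)C)C(C)C)CC[C@]2(C)C(=O)[O-])cc1.CC([NH3+])c1ccccc1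
A1 | alternative 1 | podocarpic acid | C[C@]1(C(=O)O)CCC[C@]2(C)c3cc(O)ccc3CC[C@@H]12
A2 | alternative 1 | 11,12-dimethoxy-7-oxoicetexa-8,10(20),11,13-tetraen-19,6-olide | CC(C)c1c(OC)c(OC)c2c(C(=O)[C@H]3OC(=O)[C@@]4(C)CCCC(=C2)[C@@H]34)c1
A3 | alternative 2 | cyclobutane photoadduct with bonds C5–C10 and C6–C7 | O=C1c2c(OC)c(OC)c(C(C)C)c(OC)c2[C@@H]5[C@H]3OC(=O)[C@@]4(C)CC[C@@H](O[Si](C)(C)C(C)(C)C)[C@@]15[C@@H]34
A4 | alternative 3 | tricyclic C20 aryl ketone with C7 methyl ester | COc1c(OC)c(C(C)C)cc2c1C(=O)[C@H]3[C@H](O[Si](C)(C)C(C)(C)C)CC[C@](C)(C(=O)OC(C)(C)C)[C@@H]3CC2C(=O)OC
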